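**Strategy**

The target is numbered from the carboxyl carbon C1 to C17, the methylene on furan C3. The oxirane (O, C6, C7) has a fully substituted C6 (CH3 and C5H2) and a C7 carrying H and C8H2, so it maps onto a C6 methyl ketone with a C7 chloride and can be built by C–C bond formation at a carbonyl, with no oxidant that would have to spare the 3-substituted furan ring and the C10=C11 and C14=C15 olefins.
Retrosynthetic cuts, in order: C1 ester, C2=C3 (cross-metathesis), O–C7 (chlorohydrin closure), C5–C6 (Grignard addition to the α-chloroketone), C6–CH3 and C7–Cl (from a C6 aldehyde), C16–C17 and C8–C9 (two copper-catalysed alkyl–allyl couplings).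
Forward, the chain is joined in the order C8–C9, C16–C17 (furan bought intact), C7–Cl, C6–CH3, C5–C6; then the oxirane, the only ring formed, closes at O–C7, the C2=C3 olefin is installed and the ester is hydrolysed.
Stereochemistry: C7 is set as the (R)-chloride by enamine catalysis and becomes (S) by inversion on ring closure; C6 (S) comes from 1,2-induction by the C7–Cl centre in the Grignard addition; the C14 olefin is that of geranyl acetate, C10 comes from E-selective allylic oxidation and C2 from the E preference of the metathesis.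

Key step: step 12

Assumption: the (5R) enantiomer of the imidazolidinone catalyst is taken to give the (2R)-chloroaldehyde, as the face-shielding model of its E-enamine predicts; its mirror image would be used if the sense were the opposite.

**Route**

Step 1
Reactants: 1 geranyl acetate
Product: 2 (2E,6E)-8-hydroxy-3,7-dimethylocta-2,6-dien-1-yl acetate
Conditions: SeO2 (0.3 equiv), t-BuOOH (70% aq.), salicylic acid (cat.), CH2Cl2, 25 °C
Reagents that add atoms: selenium dioxide, O=[Se]=O; tert-butyl hydroperoxide, CC(C)(C)OO
Why: Riley allylic oxidation (ene reaction of tetravalent selenium at the electron-rich 6,7-olefin, the 2,3-olefin being deactivated by the allylic acetate, then a [2,3]-sigmatropic shift) oxidises the methyl group trans to the C5 methylene, so the olefin that becomes C10=C11 of the target should be E.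

Step 2
Reactants: 2 (2E,6E)-8-hydroxy-3,7-dimethylocta-2,6-dien-1-yl acetate
Product: 3 (2E,6E)-8-bromo-3,7-dimethylocta-2,6-dien-1-yl acetate
Conditions: CBr4, PPh3, CH2Cl2, −20 to 0 °C
Reagents that add atoms: carbon tetrabromide, BrC(Br)(Br)Br
Why: Appel bromination, in which bromide displaces the alkoxyphosphonium group by SN2 at the primary allylic carbon under neutral conditions, leaving the acetate and both olefin geometries untouched.

Step 3
Reactants: 3 (2E,6E)-8-bromo-3,7-dimethylocta-2,6-dien-1-yl acetate; 4 2-(2-bromoethyl)-1,3-dioxolane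
Product: 6 acetal acetate (2E,6E)-10-(1,3-dioxolan-2-yl)-3,7-dimethyldeca-2,6-dien-1-yl acetate, via acetal Grignard reagent 5 (not isolated)
Conditions: 4, Mg, THF, 25 °C; then added slowly to 3, Li2CuCl4 (3 mol %), THF, −78 to −30 °C
Reagents that add atoms: none
Why: Kochi-type coupling, in which the primary alkyl Grignard reagent is transferred through a monovalent organocopper species (formed from Li2CuCl4) to the primary allylic bromide with SN2 regiochemistry and retention of the E olefin to form the C8–C9 bond; at −78 °C the bromide should react far faster than the allylic acetate or its carbonyl group.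

Step 4
Reactants: 6 acetal acetate
Product: 7 acetal alcohol (2E,6E)-10-(1,3-dioxolan-2-yl)-3,7-dimethyldeca-2,6-dien-1-ol
Conditions: K2CO3 (cat.), MeOH, 25 °C
Reagents that add atoms: none
Why: Base-catalysed transesterification (methanolysis) frees the primary allylic alcohol, and the dioxolane is inert to base.

Step 5
Reactants: 7 acetal alcohol
Product: 8 allylic chloride 2-[(4E,8E)-10-chloro-4,8-dimethyldeca-4,8-dien-1-yl]-1,3-dioxolane
Conditions: NCS, Me2S, CH2Cl2, −30 to 0 °C
Reagents that add atoms: N-chlorosuccinimide, ClN1C(=O)CCC1=O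
Why: Corey–Kim chlorination, in which the alkoxysulfonium salt collapses by SN2 attack of chloride at the primary allylic carbon under neutral conditions, without allylic transposition, E/Z isomerisation or acid that would touch the acetal.

Step 6
Reactants: 9 furan-3-ylmethanol
Product: 10 3-(chloromethyl)furan
Conditions: SOCl2, pyridine, Et2O, 0 °C; used at once
Reagents that add atoms: thionyl chloride, O=S(Cl)Cl
Why: Chlorodehydroxylation through the chlorosulfite ester with pyridine as acid scavenger gives the reactive furylmethyl chloride, which is made fresh because it does not store well.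

Step 7
Reactants: 8 allylic chloride; 10 3-(chloromethyl)furan
Product: 12 furyl diene acetal 2-[(4E,8E)-11-(furan-3-yl)-4,8-dimethylundeca-4,8-dien-1-yl]-1,3-dioxolane, via furylmethyl Grignard reagent 11 (not isolated)
Conditions: 10, Mg (activated), THF, 0 °C, slow addition; then 8, Li2CuCl4 (5 mol %), THF, 0 °C
Reagents that add atoms: none
Why: Kochi-type coupling of the benzylic-type 3-furylmethyl Grignard reagent with the primary allylic chloride through a monovalent organocopper species forms the C16–C17 bond at the exocyclic carbon with SN2 regiochemistry and retention of the C14 E olefin, and the dioxolane tolerates the Grignard reagent.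

Step 8
Reactants: 12 furyl diene acetal
Product: 13 aldehyde (5E,9E)-12-(furan-3-yl)-5,9-dimethyldodeca-5,9-dienal
Conditions: 1 M aq. HCl, THF, 25 °C; NaHCO3 quench as soon as 12 is consumed
Reagents that add atoms: water, O
Why: Acid-catalysed acetal hydrolysis through the oxocarbenium ion; dilute acid at room temperature with an early quench should spare the 3-alkylfuran and the trisubstituted olefins.

Step 9
Reactants: 13 aldehyde
Product: 14 (2R,5E,9E)-2-chloro-12-(furan-3-yl)-5,9-dimethyldodeca-5,9-dienal
Conditions: (5R)-5-benzyl-2,2,3-trimethylimidazolidin-4-one·TFA (10 mol %), 2,3,4,5,6,6-hexachlorocyclohexa-2,4-dien-1-one (1.2 equiv), acetone, −30 °C; cold pentane filtration, used at once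
Reagents that add atoms: 2,3,4,5,6,6-hexachlorocyclohexa-2,4-dien-1-one, O=C1C(Cl)=C(Cl)C(Cl)=C(Cl)C1(Cl)Cl
Why: Enamine-catalysed enantioselective α-chlorination, in which the E-enamine, far more nucleophilic than the furan or the olefins, takes chlorine from the perchlorinated dienone on the face not shielded by the catalyst benzyl group and so sets C7 as (R); the configurationally labile product is carried on without delay.

Step 10
Reactants: 14 (R)-α-chloroaldehyde
Product: 15 (3R,6E,10E)-3-chloro-13-(furan-3-yl)-6,10-dimethyltrideca-6,10-dien-2-ol (both C2 epimers)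
Conditions: MeMgBr, Et2O, −78 °C; aq. NH4Cl at −78 °C
Reagents that add atoms: methylmagnesium bromide, C[Mg]Br
Why: Grignard 1,2-addition to the aldehyde forms the C6–CH3 bond; the carbinol centre forms as a mixture that does not matter because it is oxidised next, and the cold quench prevents premature oxirane formation.

Step 11
Reactants: 15 secondary chlorohydrin
Product: 16 (R)-α-chloro methyl ketone (3R,6E,10E)-3-chloro-13-(furan-3-yl)-6,10-dimethyltrideca-6,10-dien-2-one
Conditions: Dess–Martin periodinane, NaHCO3, CH2Cl2, 0 to 25 °C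
Reagents that add atoms: none
Why: Dess–Martin oxidation of the secondary alcohol under buffered, near-neutral conditions should give the α-chloroketone without enolising the C7 centre and without touching the furan or the olefins.

Step 12
Reactants: 16 (R)-α-chloro methyl ketone; 17 but-3-en-1-ylmagnesium bromide
Product: 18 (5S,6R,9E,13E)-6-chloro-16-(furan-3-yl)-5,9,13-trimethylhexadeca-1,9,13-trien-5-ol, the (6S,7R) chlorohydrin in target numbering
Conditions: 17 (1.5 equiv), THF/Et2O, −90 to −78 °C; aq. NH4Cl at −78 °C
Reagents that add atoms: none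
Why: Irreversible 1,2-addition of the primary alkyl Grignard reagent to the C6 carbonyl forms the C5–C6 bond and the C6 tertiary alkoxide next to the C7 chloride, the closest known reaction type being the Cornforth chlorohydrin addition of an alkylmagnesium halide to an α-chloro methyl ketone at low temperature. No ring closes in this step; the O–C7 bond of the oxirane is made only in step 13. The new C6 stereocentre is controlled by C7: the ketone reacts through the conformer with the C=O and C7–Cl dipoles opposed (the polar Felkin–Anh model gives the same product) and the nucleophile passes the C7 hydrogen, not the C8 methylene, which places C5 anti to C8 and the oxygen antiperiplanar to chlorine, i.e. the (6S,7R) chlorohydrin. The step needs facial selectivity and addition in preference to deprotonation at C7; the first is secured by the C–Cl dipole together with the H versus CH2 size difference at C7, the second by the high electrophilicity of the α-chloroketone, the low temperature and the cold, non-basic quench. Because the nucleophile ends trans to C8, the larger C5 residue has to be the Grignard reagent and the methyl group has to be on the ketone already, which is why the C6–CH3 bond is made first.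

Step 13
Reactants: 18 (6S,7R) chlorohydrin
Product: 19 epoxy triene (2S,3S)-2-(but-3-en-1-yl)-3-[(3E,7E)-10-(furan-3-yl)-3,7-dimethyldeca-3,7-dien-1-yl]-2-methyloxirane
Conditions: K2CO3, MeOH, 25 °C
Reagents that add atoms: none
Why: Intramolecular Williamson etherification, in which the tertiary alkoxide displaces chloride in a 3-exo-tet SN2 closure with inversion at C7 (R to S) and retention at C6, so that the C5 and C8 chains end trans on the oxirane and the methyl group cis to C8.

Step 14
Reactants: 19 epoxy triene; 20 methyl methacrylate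
Product: 21 methyl (2E)-5-{(2S,3S)-3-[(3E,7E)-10-(furan-3-yl)-3,7-dimethyldeca-3,7-dien-1-yl]-2-methyloxiran-2-yl}-2-methylpent-2-enoate
Conditions: second-generation Grubbs catalyst RuCl2(=CHPh)(PCy3)(H2IMes) (5 mol %), 20 (10 equiv), CH2Cl2, 40 °C
Reagents that add atoms: none
Why: Olefin cross-metathesis, in which the ruthenium alkylidene engages only the monosubstituted olefin while the trisubstituted C10 and C14 olefins, the furan and the oxirane stay spectators, and the conjugated trisubstituted enoate forms as the thermodynamically preferred E isomer.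

Step 15
Reactants: 21 methyl ester
Product: 22 CNP0308047.1, (2E)-5-{(2S,3S)-3-[(3E,7E)-10-(furan-3-yl)-3,7-dimethyldeca-3,7-dien-1-yl]-2-methyloxiran-2-yl}-2-methylpent-2-enoic acid
Conditions: LiOH·H2O, THF/MeOH/H2O, 25 to 40 °C; then 0.5 M HCl to pH 4–5 at 0 °C with EtOAc present
Reagents that add atoms: lithium hydroxide, [Li+].[OH-]
Why: Saponification (acyl-oxygen ester hydrolysis) by hydroxide, to which the trisubstituted oxirane is inert, followed by acidification only to pH 4–5 in the cold so that the epoxy acid is extracted before it can be opened.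

**Compound list**

1 | geranyl acetate | CC(=O)OC/C=C(\C)CCC=C(C)C | starting material
2 | (2E,6E)-8-hydroxy-3,7-dimethylocta-2,6-dien-1-yl acetate | CC(=O)OC/C=C(\C)CC/C=C(\C)CO | intermediate
3 | (2E,6E)-8-bromo-3,7-dimethylocta-2,6-dien-1-yl acetate | CC(=O)OC/C=C(\C)CC/C=C(\C)CBr | intermediate
4 | 2-(2-bromoethyl)-1,3-dioxolane | BrCCC1OCCO1 | starting material
5 | [2-(1,3-dioxolan-2-yl)ethyl]magnesium bromide | Br[Mg]CCC1OCCO1 | intermediate (not isolated)
6 | (2E,6E)-10-(1,3-dioxolan-2-yl)-3,7-dimethyldeca-2,6-dien-1-yl acetate | CC(=O)OC/C=C(\C)CC/C=C(\C)CCCC1OCCO1 | intermediate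
7 | (2E,6E)-10-(1,3-dioxolan-2-yl)-3,7-dimethyldeca-2,6-dien-1-ol | OC/C=C(\C)CC/C=C(\C)CCCC1OCCO1 | intermediate
8 | 2-[(4E,8E)-10-chloro-4,8-dimethyldeca-4,8-dien-1-yl]-1,3-dioxolane | ClC/C=C(\C)CC/C=C(\C)CCCC1OCCO1 | intermediate
9 | furan-3-ylmethanol | OCc1ccoc1 | starting material
10 | 3-(chloromethyl)furan | ClCc1ccoc1 | intermediate
11 | (furan-3-ylmethyl)magnesium chloride | Cl[Mg]Cc1ccoc1 | intermediate (not isolated)
12 | 2-[(4E,8E)-11-(furan-3-yl)-4,8-dimethylundeca-4,8-dien-1-yl]-1,3-dioxolane | C/C(=C\CCc1ccoc1)CC/C=C(\C)CCCC1OCCO1 | intermediate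
13 | (5E,9E)-12-(furan-3-yl)-5,9-dimethyldodeca-5,9-dienal | C/C(=C\CCc1ccoc1)CC/C=C(\C)CCCC=O | intermediate
14 | (2R,5E,9E)-2-chloro-12-(furan-3-yl)-5,9-dimethyldodeca-5,9-dienal | C/C(=C\CCc1ccoc1)CC/C=C(\C)CC[C@@H](Cl)C=O | intermediate
15 | (3R,6E,10E)-3-chloro-13-(furan-3-yl)-6,10-dimethyltrideca-6,10-dien-2-ol (C2 epimers) | C/C(=C\CCc1ccoc1)CC/C=C(\C)CC[C@@H](Cl)C(C)O | intermediate
16 | (3R,6E,10E)-3-chloro-13-(furan-3-yl)-6,10-dimethyltrideca-6,10-dien-2-one | C/C(=C\CCc1ccoc1)CC/C=C(\C)CC[C@@H](Cl)C(C)=O | intermediate
17 | but-3-en-1-ylmagnesium bromide (solution) | C=CCC[Mg]Br | starting material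
18 | (5S,6R,9E,13E)-6-chloro-16-(furan-3-yl)-5,9,13-trimethylhexadeca-1,9,13-trien-5-ol | C/C(=C\CCc1ccoc1)CC/C=C(\C)CC[C@@H](Cl)[C@@](C)(O)CCC=C | intermediate
19 | (2S,3S)-2-(but-3-en-1-yl)-3-[(3E,7E)-10-(furan-3-yl)-3,7-dimethyldeca-3,7-dien-1-yl]-2-methyloxirane | C/C(=C\CCc1ccoc1)CC/C=C(\C)CC[C@@H]1O[C@@]1(C)CCC=C | intermediate
20 | methyl methacrylate | C=C(C)C(=O)OC | starting material
21 | methyl (2E)-5-{(2S,3S)-3-[(3E,7E)-10-(furan-3-yl)-3,7-dimethyldeca-3,7-dien-1-yl]-2-methyloxiran-2-yl}-2-methylpent-2-enoate | C/C(=C\CCc1ccoc1)CC/C=C(\C)CC[C@@H]1O[C@@]1(C)CC/C=C(\C)C(=O)OC | intermediate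
22 | CNP0308047.1, (2E)-5-{(2S,3S)-3-[(3E,7E)-10-(furan-3-yl)-3,7-dimethyldeca-3,7-dien-1-yl]-2-methyloxiran-2-yl}-2-methylpent-2-enoic acid | C/C(=C\CCc1ccoc1)CC/C=C(\C)CC[C@@H]1O[C@@]1(C)CC/C=C(\C)C(=O)O | target

**Count**

Total step count: 15.
Longest linear sequence: 14 steps, from geranyl acetate 1 through steps 1–5 and 7–15; step 6 lies on the furan branch.

**The three steps most likely to fail**

Step 12 (key step). The open transition state may discriminate too weakly between the two faces of the C6 carbonyl, and the Grignard reagent may deprotonate at C7, which returns ketone and erodes the chloride configuration. The fallback hands facial control to a closed six-membered allylboration transition state under a chiral diol catalyst and rebuilds the C3 terminus by olefination instead of metathesis. It sets out from chloroketone 16 and comes back to the route at methyl ester 21, by-passing 18, 19 and step 14. Allyldiisopropoxyborane with the matched enantiomer of 3,3′-dibromo-1,1′-bi-2-naphthol (15 mol %, toluene/PhCF3, −35 °C) should give the allyl chlorohydrin (4S,5R,8E,12E)-5-chloro-15-(furan-3-yl)-4,8,12-trimethylpentadeca-1,8,12-trien-4-ol F1. K2CO3 in MeOH closes it to the allyl oxirane (2S,3S)-3-[(3E,7E)-10-(furan-3-yl)-3,7-dimethyldeca-3,7-dien-1-yl]-2-methyl-2-(prop-2-en-1-yl)oxirane F2. 9-BBN in THF should add only to the monosubstituted olefin to give the B-alkyl-9-borabicyclo[3.3.1]nonane adduct F3, which is oxidised in the same flask with NaBO3·4H2O to 3-{(2S,3S)-3-[(3E,7E)-10-(furan-3-yl)-3,7-dimethyldeca-3,7-dien-1-yl]-2-methyloxiran-2-yl}propan-1-ol F4. Dess–Martin periodinane with NaHCO3 gives the corresponding propanal F5, and Wittig olefination with methyl 2-(triphenylphosphoranylidene)propanoate (CH2Cl2, 25 °C) should give the E-enoate 21.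

Step 7. The reactive furylmethyl halide may self-couple during magnesium insertion, the nucleophile may bond through furan C2 instead of the exocyclic carbon, and the copper species may attack the allylic chloride in the SN2′ sense at C14. The fallback generates the furylmethyl nucleophile by deprotonation of a sulfone instead of metal insertion. It sets out from 3-(chloromethyl)furan 10 and allylic chloride 8 and comes back at furyl diene acetal 12. PhSO2Na in DMF converts 10 into 3-[(phenylsulfonyl)methyl]furan F6. Its lithio derivative (n-BuLi, THF, −78 °C) is alkylated by 8 at the sulfonyl-bearing carbon to give 2-[(4E,8E)-11-(furan-3-yl)-4,8-dimethyl-11-(phenylsulfonyl)undeca-4,8-dien-1-yl]-1,3-dioxolane F7. Reductive desulfonylation with Na(Hg) and Na2HPO4 in MeOH at −20 °C then gives 12.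

Step 3. The Grignard reagent or the organocopper intermediate may attack the allylic acetate (carbonyl addition or displacement of acetate), and some SN2′ coupling at C10 may occur. The fallback brings in C8 as a sulfonyl-stabilised carbanion that leaves the ester alone. It sets out from bromoacetal 4 and bromide 3 and comes back at acetal acetate 6. PhSO2Na in DMF at 60 °C converts 4 into 2-[2-(phenylsulfonyl)ethyl]-1,3-dioxolane F8. Lithiation (n-BuLi, THF, −78 °C) and alkylation with 3 gives (2E,6E)-10-(1,3-dioxolan-2-yl)-3,7-dimethyl-9-(phenylsulfonyl)deca-2,6-dien-1-yl acetate F9. Reductive desulfonylation with Na(Hg) and Na2HPO4 in MeOH at −20 °C returns 6; any acetate lost in the methanolic medium merely anticipates step 4 and gives alcohol 7.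

**Further compounds**

F1 | step 12 | (4S,5R,8E,12E)-5-chloro-15-(furan-3-yl)-4,8,12-trimethylpentadeca-1,8,12-trien-4-ol | C/C(=C\CCc1ccoc1)CC/C=C(\C)CC[C@@H](Cl)[C@@](C)(O)CC=C
F2 | step 12 | (2S,3S)-3-[(3E,7E)-10-(furan-3-yl)-3,7-dimethyldeca-3,7-dien-1-yl]-2-methyl-2-(prop-2-en-1-yl)oxirane | C/C(=C\CCc1ccoc1)CC/C=C(\C)CC[C@@H]1O[C@@]1(C)CC=C
F3 | step 12 | 9-(3-{(2S,3S)-3-[(3E,7E)-10-(furan-3-yl)-3,7-dimethyldeca-3,7-dien-1-yl]-2-methyloxiran-2-yl}propyl)-9-borabicyclo[3.3.1]nonane | C/C(=C\CCc1ccoc1)CC/C=C(\C)CC[C@@H]1O[C@@]1(C)CCCB1C2CCCC1CCC2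
F4 | step 12 | 3-{(2S,3S)-3-[(3E,7E)-10-(furan-3-yl)-3,7-dimethyldeca-3,7-dien-1-yl]-2-methyloxiran-2-yl}propan-1-ol | C/C(=C\CCc1ccoc1)CC/C=C(\C)CC[C@@H]1O[C@@]1(C)CCCO
F5 | step 12 | 3-{(2S,3S)-3-[(3E,7E)-10-(furan-3-yl)-3,7-dimethyldeca-3,7-dien-1-yl]-2-methyloxiran-2-yl}propanal | C/C(=C\CCc1ccoc1)CC/C=C(\C)CC[C@@H]1O[C@@]1(C)CCC=O
F6 | step 7 | 3-[(phenylsulfonyl)methyl]furan | O=S(=O)(Cc1ccoc1)c1ccccc1
F7 | step 7 | 2-[(4E,8E)-11-(furan-3-yl)-4,8-dimethyl-11-(phenylsulfonyl)undeca-4,8-dien-1-yl]-1,3-dioxolane | C/C(=C\CC(c1ccoc1)S(=O)(=O)c1ccccc1)CC/C=C(\C)CCCC1OCCO1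
F8 | step 3 | 2-[2-(phenylsulfonyl)ethyl]-1,3-dioxolane | O=S(=O)(CCC1OCCO1)c1ccccc1
F9 | step 3 | (2E,6E)-10-(1,3-dioxolan-2-yl)-3,7-dimethyl-9-(phenylsulfonyl)deca-2,6-dien-1-yl acetate | CC(=O)OC/C=C(\C)CC/C=C(\C)CC(CC1OCCO1)S(=O)(=O)c1ccccc1
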